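**Plan**

- Cuts, last first: C4'–O and C3'–OH together (one syn oxidative cyclisation) give absinthin; C2–C2' and C3–C5' (Diels–Alder) give two molecules of one 10β-hydroxy-guaia-2,4-dienolide; the diene and C10–O go back through a 1β,10β-epoxide to kauniolide; C1–C5 goes back to costunolide.
- Enabling feature: in the ten-membered germacranolide ring C1 (of C1=C10) faces C5 (of C4=C5), so one C1–C5 bond divides it into the cyclopentene (C1–C5) and the cycloheptene (C1, C5–C10) of each half, with the 6α,12-lactone already fused at C6–C7.
- Forward: ten-membered ring → 5/7 bicycle (P450 enzyme) → 11-methyl lactone → epoxide → cyclopentadiene → norbornene by dimerisation → bridging tetrahydrofuran.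
- Stereochemistry: C6 and C7 from costunolide; C5 from the enzyme (steers the epoxidation, later trigonal); C11 by enolate protonation; C10/C10' by β-face epoxidation; C1, C2, C3, C1', C2', C5' by hydrogen shift and endo, α-face cycloaddition; C3', C4' by suprafacial addition on the exo face.

Key step: step 1

Assumption: guaiane numbering is used throughout, α/β as in the usual guaianolide projection, primed atoms for the half of the dimer that reacts as the diene; intermediate 2 is drawn with the 3α (3R) hydroxyl attributed to the enzymatic oxidation; kauniolide synthase and its reductase are taken to be available as recombinant yeast microsomes.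

**Route**

Step 1
Reactants: 1 costunolide
Product: 3 kauniolide, via 3α-hydroxycostunolide 2 (not isolated)
Conditions: kauniolide synthase (cytochrome P450) and P450 reductase in yeast microsomes, NADP+ (cat.), glucose 6-phosphate, glucose-6-phosphate dehydrogenase, air, phosphate buffer pH 7.5, 30 °C
Reagents that add atoms: none
Why: The enzyme's high-valent iron-oxo centre abstracts the allylic hydrogen at C3 and returns hydroxyl to give 3α-hydroxycostunolide 2, which does not leave the pocket: the hydroxyl departs as water, the resulting allyl cation spread over C3, C4 and C5 is captured at C5 by C1 of the C1=C10 π bond across the ring, and the tertiary C10 cation sheds H1 to restore a C1=C10 double bond. The nearest flask chemistry is the transannular cation–olefin cyclisation of germacra-1(10),4-dienes, started here by allylic ionisation rather than by a proton. The single new bond closes the cyclopentene in the 5-exo sense relative to the attacking olefin (C10 remains outside it), and the remainder of the ten-membered ring becomes the cycloheptene, the 7-endo counterpart of the same event. C5, the one new stereocentre, is fixed by the conformation in which the protein binds the E,E-diene, C1 reaching C5 on the face that leaves H5 α and trans to H6β. The step needs hydroxylation at C3 alone and C1–C5 bonding instead of the C5–C10 (decalin) closure that protonation causes; the active site supplies both, assisted by the substrate, whose two E olefins hold C1 close to C5 and whose C3 is allylic to C4=C5, so that ionisation makes C5 the electrophile.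

Step 2
Reactants: 3 kauniolide
Product: 4 11β,13-dihydrokauniolide
Conditions: NaBH4, MeOH, 0 °C
Reagents that add atoms: none
Why: Conjugate hydride addition of NaBH4 to the α-methylene-γ-lactone (1,4-reduction) leaves the isolated tri- and tetrasubstituted olefins untouched, and protonation of the lactone enolate in methanol, reversible under the methoxide formed, should give the more stable 11S centre with the new methyl α, trans to C8 on the lactone ring, which also removes the only dienophile that could compete in the later cycloaddition.

Step 3
Reactants: 4 11β,13-dihydrokauniolide; 5 3-chloroperbenzoic acid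
Product: 6 1β,10β-epoxy-5αH,11βH-guai-3-en-12,6α-olide
Conditions: mCPBA (1.05 equiv), CH2Cl2, −20 → 0 °C
Reagents that add atoms: 3-chloroperbenzoic acid, OOC(=O)c1cccc(Cl)c1
Why: Prilezhaev epoxidation in which the peracid should prefer the tetrasubstituted, more electron-rich C1=C10 bond over trisubstituted C3=C4 and approach the convex β face, the α face being screened by H5α and the α-oriented lactone oxygen on C6, as in the arglabin series where this olefin gives the 1β,10β-epoxide; this sets C10 with its oxygen β.

Step 4
Reactants: 6 1β,10β-epoxy-5αH,11βH-guai-3-en-12,6α-olide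
Product: 8 10β-hydroxy-11βH-guaia-1(5),3-dien-12,6α-olide, via silyl ether 7 (not isolated)
Conditions: TMSOTf, 2,6-lutidine, toluene, −78 °C; DBU, −78 → 0 °C; then K2CO3 (cat.), MeOH, 0 °C
Reagents that add atoms: none
Why: Noyori-type opening of an epoxide with a silyl triflate and an amine base to an allylic silyl ether: the silylated oxirane should break at C1–O because DBU removes the allylic H5, which lies anti to that bond on the α face (loss of the equally allylic H2 would lead into the same diene manifold), so that a conjugated cyclopentadiene results while the C10–O bond and its β configuration stay untouched, and mild methanolysis then frees the tertiary alcohol without acid that would ionise the dienyl carbinol.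

Step 5
Reactants: 8 10β-hydroxy-11βH-guaia-1(5),3-dien-12,6α-olide (two molecules)
Product: 10 absinthin, via 1αH-2,4-diene 9 (not isolated)
Conditions: neat film (or toluene, about 2 M), Ar, dark, 25–40 °C, several days
Reagents that add atoms: none
Why: Suprafacial [1,5]-sigmatropic hydrogen shifts interconvert the cyclopentadiene isomers at ambient temperature, the manifold thought to link the natural monomer artabsin to absinthin, and the 1αH-2,4-diene 9, the only isomer with an unhindered cis-disubstituted C2=C3 dienophile, should be drained by a thermal endo Diels–Alder dimerisation (C2'=C3'–C4'=C5' of one molecule with C2=C3 of the other, bonds C2–C2' and C3–C5') in which each partner reacts on its α face, anti to C10 on C1, which fixes C1 and C1' (H α) and sets C2, C3, C2' and C5' while placing C10' on the one-carbon bridge syn to the new C3'=C4' bond, in line with the spontaneous neat dimerisation of closely related 1αH-guaia-2,4-dienes.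

Step 6
Reactants: 10 absinthin; 11 Re2O7
Product: 12 anabsin
Conditions: Re2O7, 2,6-lutidine, CH2Cl2, 0 °C → rt; then H2O2, aq. NaHCO3, 0 °C
Reagents that add atoms: Re2O7 (dirhenium heptoxide), O=[Re](=O)(=O)O[Re](=O)(=O)=O
Why: Kennedy-type oxidative cyclisation of a bishomoallylic tertiary alcohol by heptavalent rhenium: the C10' perrhenate ester, held over the exo face of the C3'=C4' norbornene bond by the C1' bridge, should add its O–Re=O unit suprafacially so that the ether oxygen bonds to C4' and the oxo-derived hydroxyl to C3' on the same exo face (both new centres follow from the tether), whereas the C10 alcohol of the other half is only homoallylic to C4=C5 and cannot cyclise.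

**Compound list**

1 | costunolide, (6R,7S)-germacra-1(10)E,4E,11(13)-trien-12,6α-olide | C/C1=C\CC/C(C)=C/[C@H]2OC(=O)C(=C)[C@@H]2CC1 | starting material
2 | 3α-hydroxycostunolide (3R) | C/C1=C\C[C@@H](O)/C(C)=C/[C@H]2OC(=O)C(=C)[C@@H]2CC1 | intermediate
3 | kauniolide, 5αH,6βH,7αH-guaia-1(10),3,11(13)-trien-12,6α-olide | CC1=CCC2=C(C)CC[C@H]3C(=C)C(=O)O[C@@H]3[C@@H]12 | intermediate
4 | 11β,13-dihydrokauniolide, (11S)-5αH-guaia-1(10),3-dien-12,6α-olide, 11-methyl α | CC1=CCC2=C(C)CC[C@H]3[C@H](C)C(=O)O[C@@H]3[C@@H]12 | intermediate
5 | 3-chloroperbenzoic acid | OOC(=O)c1cccc(Cl)c1 | starting material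
6 | 1β,10β-epoxy-5αH,11βH-guai-3-en-12,6α-olide (11β,13-dihydro-arglabin type) | CC1=CC[C@]2(O3)[C@]3(C)CC[C@H]4[C@H](C)C(=O)O[C@@H]4[C@@H]12 | intermediate
7 | 10β-trimethylsilyloxy-11βH-guaia-1(5),3-dien-12,6α-olide (silyl ether) | CC1=CCC2=C1[C@H]3OC(=O)[C@@H](C)[C@@H]3CC[C@]2(C)O[Si](C)(C)C | intermediate
8 | 10β-hydroxy-11βH-guaia-1(5),3-dien-12,6α-olide (10-methyl α) | CC1=CCC2=C1[C@H]3OC(=O)[C@@H](C)[C@@H]3CC[C@]2(C)O | intermediate
9 | 10β-hydroxy-1αH,11βH-guaia-2,4-dien-12,6α-olide (reactive monomer) | CC1=C2[C@H]3OC(=O)[C@@H](C)[C@@H]3CC[C@](C)(O)[C@@H]2C=C1 | intermediate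
10 | absinthin: endo [4+2] dimer of 9, bonds C2–C2' and C3–C5', norbornene C3'=C4', C1' bridge with C10' syn to that olefin, both halves 1αH and 10β-OH | CC1=C2[C@H]3OC(=O)[C@@H](C)[C@@H]3CC[C@](C)(O)[C@@H]2[C@H]2[C@@H]3[C@@H]4[C@@]([C@H]5OC(=O)[C@@H](C)[C@@H]5CC[C@]4(C)O)(C(C)=C3)[C@@H]12 | intermediate
11 | Re2O7 (dirhenium heptoxide) | O=[Re](=O)(=O)O[Re](=O)(=O)=O | starting material
12 | anabsin: absinthin with a C10'–O–C4' ether bridge and an exo 3'-hydroxyl cis to the ether oxygen | CC1=C2[C@H]3OC(=O)[C@@H](C)[C@@H]3CC[C@](C)(O)[C@@H]2[C@H]2[C@@H]3[C@@H]4[C@]5([C@H]6OC(=O)[C@@H](C)[C@@H]6CC[C@]4(C)O[C@@]5(C)[C@H]3O)[C@@H]12 | target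

**Totals**

Total steps: 6. Longest linear sequence: 6 steps (1 → 3 → 4 → 6 → 8 → 10 → 12; the dimerisation joins two molecules of the same intermediate, so there is no second branch).

**Steps most likely to fail**

Step 4. The silylated oxirane may break at C10–O instead of C1–O and shed a C14 or C9 proton, which would give a 1β-silyloxy-10(14)-ene in place of the cyclopentadiene; the dienyl silyl ether may also ionise under the Lewis acid. The fallback sets out from 4 and comes back at 9, and it oxygenates C10 by an ene reaction instead of an epoxide opening. Dihydrokauniolide 4 would be irradiated with visible light under O2 with tetraphenylporphyrin in CH2Cl2 at −30 °C to partial conversion. Singlet oxygen should add to the β face of the tetrasubstituted C1=C10 bond at C10 and take H2β (Schenck ene reaction), giving 10β-hydroperoxy-5αH,11βH-guaia-1,3-dien-12,6α-olide F1. PPh3 at −30 °C would reduce it to 10β-hydroxy-5αH,11βH-guaia-1,3-dien-12,6α-olide F2. In F2 the hydrogen on C5 is α, so its suprafacial [1,5] shift to C1 should deliver 9 directly, and the route continues within step 5.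

Step 5. The free dienyl carbinol may ionise and lose water, or oxidise, faster than the slow bimolecular cycloaddition drains the hydrogen-shift manifold, and isomers other than 9 may be drawn into cross-dimers or into dimers epimeric at C1. The fallback sets out from 7 and comes back at 10, and it carries the carbinol through the cycloaddition as its silyl ether. Silyl ether 7 would be isolated by a non-aqueous work-up of step 4 (no methanolysis) and kept neat under argon at 40–60 °C. The same hydrogen shift should give 10β-trimethylsilyloxy-1αH,11βH-guaia-2,4-dien-12,6α-olide F3, which should dimerise to absinthin 10,10'-bis(trimethylsilyl) ether F4. The protected carbinol tolerates the higher temperature and shorter reaction time, and F4 can be purified on silica before K2CO3 (cat.) in MeOH at 0 °C frees absinthin 10.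

Step 6. The perrhenic acid set free may add the C10' hydroxyl to C4' without oxidation (acid-catalysed hydroalkoxylation to the deoxy ether) or dehydrate the tertiary alcohols before the perrhenate ester adds to the olefin. The fallback sets out from 10 and comes back at 12, and it forms the same two C–O bonds by an acid-free radical sequence, the Mukaiyama aerobic oxidative cyclisation. Absinthin 10 would be stirred with Co(modp)2, bis(1-morpholinocarbamoyl-4,4-dimethylpentane-1,3-dionato)cobalt (cat.), and t-BuOOH (cat.) under O2 in 2-propanol at 55 °C. The cobalt-bound C10' oxygen should close onto C4' in the 5-exo mode on the only face it can reach, and the C3' norbornyl radical should then take up O2 on its open exo face, the endo face being covered by the other half, to give the 3'-hydroperoxide of anabsin F5. PPh3 would reduce F5 to anabsin 12.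

**Further compounds**

F1 | step 4 | 10β-hydroperoxy-5αH,11βH-guaia-1,3-dien-12,6α-olide | CC1=CC=C2[C@@](C)(OO)CC[C@H]3[C@H](C)C(=O)O[C@@H]3[C@@H]12
F2 | step 4 | 10β-hydroxy-5αH,11βH-guaia-1,3-dien-12,6α-olide | CC1=CC=C2[C@@](C)(O)CC[C@H]3[C@H](C)C(=O)O[C@@H]3[C@@H]12
F3 | step 5 | 10β-trimethylsilyloxy-1αH,11βH-guaia-2,4-dien-12,6α-olide | CC1=C2[C@H]3OC(=O)[C@@H](C)[C@@H]3CC[C@](C)(O[Si](C)(C)C)[C@@H]2C=C1
F4 | step 5 | absinthin 10,10'-bis(trimethylsilyl) ether | CC1=C2[C@H]3OC(=O)[C@@H](C)[C@@H]3CC[C@](C)(O[Si](C)(C)C)[C@@H]2[C@H]2[C@@H]3[C@@H]4[C@@]([C@H]5OC(=O)[C@@H](C)[C@@H]5CC[C@]4(C)O[Si](C)(C)C)(C(C)=C3)[C@@H]12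
F5 | step 6 | 3'-hydroperoxide of anabsin (3'-OOH exo in place of 3'-OH) | CC1=C2[C@H]3OC(=O)[C@@H](C)[C@@H]3CC[C@](C)(O)[C@@H]2[C@H]2[C@@H]3[C@@H]4[C@]5([C@H]6OC(=O)[C@@H](C)[C@@H]6CC[C@]4(C)O[C@@]5(C)[C@H]3OO)[C@@H]12
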